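## The problem

Pestalone E (17) is two pentasubstituted benzene rings joined through one ketone carbon. There is no further ring and no stereocentre, so the synthesis has to solve regiochemistry and the making of one very crowded carbonyl bridge. Numbering used here: ring A is C1 (prenyl), C2 (OH), C3 (H), C4 (OH), C5 (CHO), C6; the ketone carbon is C7; ring B is C1', C2' (OH), C3' (H), C4' (CH3), C5' (Cl), C6' (OH).

C7 is bonded to C6, which lies between the prenyl-bearing C1 and the formyl-bearing C5, and to C1', which lies between the oxygenated C2' and C6'. The benzophenone is therefore tetra-ortho-substituted. Friedel–Crafts acylation and addition of an aryl metal to an acid derivative are both poor options, the more so because an acyl derivative at C6 next to the C5 aldehyde tends to collapse into a cyclic pseudo-acid form.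

Each ring keeps one hydrogen (C3, C3'), so every substituent must be placed unambiguously: the prenyl group between C6 and C2–O, the chlorine between C4'–CH3 and C6'–O.

Several groups will not survive rough treatment:
- The prenyl double bond closes onto the C2 hydroxyl under strong acid (chroman formation) and is attacked by electrophilic chlorine and by hydrogenation. Ring B must therefore be chlorinated before the rings are joined, and the last deprotection must be mild.
- The ortho-aroyl benzaldehyde is sensitive to bases and nucleophiles.
- The C5'–Cl bond rules out hydrogenolysis and forcing metal–halogen exchange conditions.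

Three features make a three-component union possible:
- C7 bears nothing but oxygen and can be supplied as carbon monoxide.
- C6 is the third oxygenated position of a phloroglucinol pattern (C2, C4, C6). In 2,4,6-trihydroxybenzaldehyde (1) its oxygen is a hydroxyl chelated to the formyl group. It stays free on bis-protection, steers the side chain to C1 by Claisen rearrangement, and can then leave as triflate.
- C1' lies between two oxygens, so its C–H is the most acidic one of a ring B bis-ether and becomes the nucleophile.

## Retrosynthesis

**17 from 16.** The four phenolic O–H bonds are masked as methoxymethyl (MOM) ethers in 16. MOM is preferred to benzyl (hydrogenolysis would take the prenyl alkene and the chlorine) and to methyl (boron tribromide would destroy the prenyl group). The same ethers are needed on ring B as directing groups for metalation. The forward step must cleave four acetals without cyclising the prenyl group onto the C2 hydroxyl.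

**16 from 9, 13 and 15.** Both bonds to C7 (C6–C7 and C7–C1') are cut at once, giving aryl triflate 9, carbon monoxide 13 and arylzinc chloride 15. Cutting only one of them would require a ring A acyl electrophile beside a free aldehyde, or a ring A carbanion beside that aldehyde; neither is attractive. The three-component cut avoids any acyl derivative on either ring. The precursors are two monocyclic arenes of ordinary complexity. The forward reaction must put CO between the partners and not couple them directly.

**15 from 12 via 14.** The C1'–Zn bond goes back to C1'–Li (14) and then to C1'–H in bis-ether 12. This C–H is the only one flanked by two MOM ethers, so deprotonation needs no halogen at C1'. The chlorine at C5' has no ortho hydrogen and cannot give an aryne. Zinc is chosen over lithium or magnesium because the aldehyde of 9 must survive.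

**12 from 11 and 10.** The two O–MOM bonds and then the C5'–Cl bond are cut, leading to 4-chloroorcinol 11 and orcinol 10. Chlorination at the start keeps electrophilic chlorine away from the prenyl group and from ring A. The forward chlorination must select the position ortho/para to the hydroxyls and next to the methyl group over the position between the hydroxyls, and must stop at one chlorine.

**9 from 8.** The S–O bond of the triflate is cut, giving phenol 8. The chelated hydroxyl that survives bis-protection is exactly the one on C6, so no extra differentiation is needed.

**8 from 6 and 7.** The trisubstituted double bond of the prenyl group is cut by retro-metathesis to the allyl compound 6 and 2-methylbut-2-ene 7. An allyl group can be placed on carbon with complete regiocontrol by Claisen rearrangement. A prenyl ether would rearrange with inversion to the 1,1-dimethylallyl isomer or migrate on to the para position.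

**6 from 4 via 5, and 4 from 2 and 3.** The C1–CH2 bond is cut by retro-Claisen to allyl ether 4, through dienone 5, and the O–allyl bond to phenol 2 and allyl bromide 3. Of the two carbons ortho to the ether oxygen, one carries the formyl group, so the allyl group can end up only on the other, the future C1. Direct C-prenylation of a phenoxide offers no such control over O- versus C-alkylation and over-alkylation.

**2 from 1.** Two O–MOM bonds are cut to 2,4,6-trihydroxybenzaldehyde 1. The aldehyde is symmetric, so leaving either chelated hydroxyl free gives the same bis-ether 2.

## Roads not taken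

**Alternative 1:** Ring B is built, not bought. The cut removes C6'–C1' and C2'–C3' and leads to 4-chloro-3-methylcyclobut-2-en-1-one A1 and a ring A propargyl siloxyalkyne A2 in which C7 is a methylene group. On heating (Danheiser benzannulation) A1 should open, add across the electron-rich triple bond of A2, open again and close by 6-pi electrocyclisation to the diarylmethane phenol A3.

- Merits: the chlorine, the methyl group and both oxygens of ring B are delivered by the reagents, so there is no chlorination regiochemistry and no risk of double chlorination. No bond is made at a crowded metal centre. In these two respects this road is better than the chosen one, where step 6 relies on the intrinsic preference of orcinol.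
- Weak points: C7 arrives as CH2 and must be oxidised to the ketone afterwards, in a molecule whose prenyl group offers more reactive allylic C–H bonds and whose rings are electron-rich. A2 needs all of ring A as in 9, plus an acetal and a homologated C6 side chain ending in a silyl ynol ether. A1 is a strained, sensitive chloroketone that needs its own synthesis.
- Comparison: the chosen plan delivers C7 at the ketone oxidation level from CO, needs ring B only two steps from orcinol, and should be several steps shorter.

**Alternative 2:** Ring A is built last. The cut removes C1–C6 and C4–C5 and leads to the prenyl-bearing 1-methoxy-1,3-bis(silyloxy)diene A4 and the aroyl ynal A5, which carries ring B, C7 and the future formyl carbon. A thermal Diels–Alder reaction followed by loss of the methoxy group should give A6, pestalone E with only ring B still protected.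

- Merits: all six ring A substituents appear in one step, ring A needs no protecting groups and no triflate, and only two MOM ethers remain to be cleaved, so the acid-sensitive prenyl phenol is exposed more briefly. In step count and protecting-group economy this road is at least as good as the chosen one and probably shorter.
- Weak points: A5 is an alkyne activated by two carbonyl groups and carries a free aldehyde; it is prone to conjugate addition and polymerisation and awkward to prepare. The regiochemistry depends on the aldehyde outweighing the aroyl ketone as the directing acceptor. If the ketone directs, the prenyl group ends up next to the formyl-bearing carbon. The silyl ketene acetal terminus of A4 may add to the aldehyde carbonyl in a Mukaiyama-type aldol reaction and not cycloadd, and the substituted diene terminus slows the cycloaddition.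
- Comparison: in the chosen plan every bond-forming step has close precedent, and its regiochemistry is fixed by the symmetry of 1 and by the Claisen rearrangement, not by a competition between two acceptors.

**Alternative 3:** C1'–C7 is formed together with C2'–O. The partners are the ring A benzoic acid A7 (aldehyde masked as dimethyl acetal), used as its caesium salt, and the ortho-silyl aryl triflate A8. Fluoride should convert A8 into aryne A9, the carboxylate oxygen should add at C2' (meta to the MOM ether), and the aryl anion at C1' should attack the ester carbonyl in a Fries-type acyl shift to give hydroxy ketone A10.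

- Merits: no transition metal, the crowded C–C bond is formed intramolecularly, C7 has the right oxidation level, and the C2' hydroxyl emerges free. It does not depend on a catalyst choosing CO insertion over direct coupling, and in that respect it is as good as the chosen plan.
- Weak points: a di-ortho-substituted benzoate is a poor nucleophile for A9. The acyl shift must pass through a four-membered transition state to a tetra-ortho-substituted ketone, and protonation of the aryl anion would stop at the aryl ester. A8 needs a long sequence to place silicon, triflate, chlorine, methyl and the ether correctly. A7 is most directly made by carbonylation of 9 after acetal protection, so ring A costs more steps than in the chosen route.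
- Comparison: the chosen plan forms both bonds to C7 in one operation from 9 itself and uses a ring B partner two steps from orcinol.

Key step: step 8

Assumption: the target is taken in the open keto-aldehyde form drawn for it, and orcinol is used as the anhydrous diol (the commercial hydrate is dried first).

## Route

Step 1
Reactants: 1 2,4,6-trihydroxybenzaldehyde
Product: 2 2-hydroxy-4,6-bis(methoxymethoxy)benzaldehyde
Conditions: MOMCl (2.2 equiv), i-Pr2NEt, CH2Cl2, 0 °C to rt
Reagents that add atoms: chloromethyl methyl ether, COCCl
Why: O-alkylation (MOM protection) under amine base; the para hydroxyl and one ortho hydroxyl react, while the remaining ortho hydroxyl is held in a hydrogen bond to the formyl oxygen and stays free. The symmetry of 1 means only one bis-ether can form.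

Step 2
Reactants: 2 2-hydroxy-4,6-bis(methoxymethoxy)benzaldehyde; 3 allyl bromide (3-bromoprop-1-ene)
Product: 4 2,4-bis(methoxymethoxy)-6-(prop-2-en-1-yloxy)benzaldehyde
Conditions: K2CO3, DMF, rt to 50 °C
Reagents that add atoms: none
Why: Williamson ether synthesis on the chelated phenol; in a dipolar aprotic solvent the phenoxide should alkylate on oxygen, and the MOM ethers and aldehyde are inert to carbonate.

Step 3
Reactants: 4 2,4-bis(methoxymethoxy)-6-(prop-2-en-1-yloxy)benzaldehyde
Product: 6 2-hydroxy-4,6-bis(methoxymethoxy)-3-(prop-2-en-1-yl)benzaldehyde, via ortho-dienone 5 (not isolated)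
Conditions: N,N-diethylaniline, 190 °C, argon
Reagents that add atoms: none
Why: Aromatic Claisen rearrangement ([3,3]-sigmatropic shift); of the two carbons ortho to the ether oxygen only one bears hydrogen, so dienone 5 forms there and tautomerises to phenol 6. The basic solvent buffers the MOM ethers.

Step 4
Reactants: 6 2-hydroxy-4,6-bis(methoxymethoxy)-3-(prop-2-en-1-yl)benzaldehyde; 7 2-methylbut-2-ene
Product: 8 2-hydroxy-4,6-bis(methoxymethoxy)-3-(3-methylbut-2-en-1-yl)benzaldehyde
Conditions: second-generation Grubbs catalyst (H2IMes)(PCy3)Cl2Ru=CHPh (3 mol %), 2-methylbut-2-ene/CH2Cl2, 40 °C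
Reagents that add atoms: none
Why: Olefin cross-metathesis of the terminal allyl group with excess 2-methylbut-2-ene, driven by loss of propene; the ruthenium carbene tolerates the free phenol and the aldehyde. The new alkene has two identical methyl groups, so no geometry arises.

Step 5
Reactants: 8 2-hydroxy-4,6-bis(methoxymethoxy)-3-(3-methylbut-2-en-1-yl)benzaldehyde
Product: 9 2-formyl-3,5-bis(methoxymethoxy)-6-(3-methylbut-2-en-1-yl)phenyl trifluoromethanesulfonate
Conditions: Tf2O, pyridine, CH2Cl2, −10 to 0 °C
Reagents that add atoms: trifluoromethanesulfonic anhydride, O=S(=O)(OS(=O)(=O)C(F)(F)F)C(F)(F)F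
Why: O-sulfonylation of the only free phenol; pyridine takes up the triflic acid, so the MOM ethers and the prenyl alkene should remain intact.

Step 6
Reactants: 10 orcinol (5-methylbenzene-1,3-diol)
Product: 11 4-chloro-5-methylbenzene-1,3-diol
Conditions: SO2Cl2 (1.0 equiv), Et2O, 0 °C to rt
Reagents that add atoms: sulfuryl chloride, ClS(Cl)(=O)=O
Why: Electrophilic aromatic chlorination; attack is expected at the carbon ortho to one hydroxyl and para to the other, next to the methyl group, in preference to the carbon between the hydroxyls. One equivalent at low temperature limits a second chlorination.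

Step 7
Reactants: 11 4-chloro-5-methylbenzene-1,3-diol
Product: 12 2-chloro-1,5-bis(methoxymethoxy)-3-methylbenzene
Conditions: MOMCl (2.5 equiv), i-Pr2NEt, CH2Cl2, 0 °C to rt
Reagents that add atoms: chloromethyl methyl ether, COCCl
Why: O-alkylation (MOM protection) of both phenols; the ethers serve later as paired directing groups for lithiation and come off with the ring A ethers at the end.

Step 8
Reactants: 12 2-chloro-1,5-bis(methoxymethoxy)-3-methylbenzene; 9 2-formyl-3,5-bis(methoxymethoxy)-6-(3-methylbut-2-en-1-yl)phenyl trifluoromethanesulfonate; 13 carbon monoxide
Product: 16 2-[3-chloro-2,6-bis(methoxymethoxy)-4-methylbenzoyl]-4,6-bis(methoxymethoxy)-3-(3-methylbut-2-en-1-yl)benzaldehyde, via aryllithium 14 (not isolated), via arylzinc chloride 15 (not isolated)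
Conditions: 12 (1.5 equiv), n-BuLi, THF, 0 °C; ZnCl2, THF, 0 °C to rt; then slow addition to 9, Pd(OAc)2 (5 mol %), di(1-adamantyl)-n-butylphosphine (10 mol %), CO (3 bar), THF/NMP, 50 °C
Reagents that add atoms: none
Why: Directed ortho-lithiation of 12 at the only C–H flanked by two MOM ethers gives 14, and ZnCl2 converts it into the far less basic arylzinc 15, which should leave the formyl group of 9 alone. Zerovalent palladium, formed from Pd(OAc)2 and the phosphine by reduction with a little 15, inserts into the C6–O bond of triflate 9, helped by the ortho formyl group and by the LiCl released in the zincation. CO then inserts to give an aroyl complex of divalent palladium in which the crowded ring A sits one atom further from the metal; 15 transmetalates, and reductive elimination forms C7–C1' and releases 16. The closest known reaction type is the palladium-catalysed carbonylative Negishi coupling of ortho-disubstituted aryl halides and triflates with organozinc reagents to hindered ketones. No ring is closed and no stereocentre is created. The selectivity needed is carbonylative over direct coupling, and the substrate secures it: direct coupling would pass through a diarylpalladium complex with four ortho substituents, whereas CO insertion relieves strain, and slow addition of 15 under CO pressure keeps the arylzinc concentration low until insertion has occurred. The step also needs chemoselectivity: the C5'–Cl bond, flanked by methyl and an ether on an electron-rich ring, should not undergo oxidative addition at 50 °C, and the trisubstituted prenyl alkene should insert into the aroyl–palladium bond more slowly than 15 transmetalates.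

Step 9
Reactants: 16 2-[3-chloro-2,6-bis(methoxymethoxy)-4-methylbenzoyl]-4,6-bis(methoxymethoxy)-3-(3-methylbut-2-en-1-yl)benzaldehyde
Product: 17 pestalone E, 2-(3-chloro-2,6-dihydroxy-4-methylbenzoyl)-4,6-dihydroxy-3-(3-methylbut-2-en-1-yl)benzaldehyde
Conditions: HCl (3 M aq), MeOH, rt to 40 °C
Reagents that add atoms: none
Why: Acid-catalysed acetal exchange with methanol removes all four MOM groups as dimethoxymethane; at this acidity and temperature the cleavage should be faster than addition of the C2 hydroxyl to the prenyl double bond. The aqueous medium returns any acetal formed at the aldehyde to the free formyl group.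

## Compound list

1 | 2,4,6-trihydroxybenzaldehyde | O=Cc1c(O)cc(O)cc1O | starting material
2 | 2-hydroxy-4,6-bis(methoxymethoxy)benzaldehyde | O=Cc1c(O)cc(OCOC)cc1OCOC | intermediate
3 | allyl bromide (3-bromoprop-1-ene) | C=CCBr | starting material
4 | 2,4-bis(methoxymethoxy)-6-(prop-2-en-1-yloxy)benzaldehyde | O=Cc1c(OCC=C)cc(OCOC)cc1OCOC | intermediate
5 | 2,4-bis(methoxymethoxy)-6-oxo-5-(prop-2-en-1-yl)cyclohexa-1,3-diene-1-carbaldehyde (racemic, not isolated) | O=CC1=C(OCOC)C=C(OCOC)C(CC=C)C1=O | intermediate
6 | 2-hydroxy-4,6-bis(methoxymethoxy)-3-(prop-2-en-1-yl)benzaldehyde | O=Cc1c(O)c(CC=C)c(OCOC)cc1OCOC | intermediate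
7 | 2-methylbut-2-ene | CC=C(C)C | starting material
8 | 2-hydroxy-4,6-bis(methoxymethoxy)-3-(3-methylbut-2-en-1-yl)benzaldehyde | O=Cc1c(O)c(CC=C(C)C)c(OCOC)cc1OCOC | intermediate
9 | 2-formyl-3,5-bis(methoxymethoxy)-6-(3-methylbut-2-en-1-yl)phenyl trifluoromethanesulfonate | CC(C)=CCc1c(OCOC)cc(OCOC)c(C=O)c1OS(=O)(=O)C(F)(F)F | intermediate
10 | orcinol (5-methylbenzene-1,3-diol) | Cc1cc(O)cc(O)c1 | starting material
11 | 4-chloro-5-methylbenzene-1,3-diol | Cc1cc(O)cc(O)c1Cl | intermediate
12 | 2-chloro-1,5-bis(methoxymethoxy)-3-methylbenzene | Cc1cc(OCOC)cc(OCOC)c1Cl | intermediate
13 | carbon monoxide | [C-]#[O+] | starting material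
14 | [3-chloro-2,6-bis(methoxymethoxy)-4-methylphenyl]lithium (not isolated) | [Li]c1c(OCOC)cc(C)c(Cl)c1OCOC | intermediate
15 | [3-chloro-2,6-bis(methoxymethoxy)-4-methylphenyl]zinc chloride (not isolated) | Cl[Zn]c1c(OCOC)cc(C)c(Cl)c1OCOC | intermediate
16 | 2-[3-chloro-2,6-bis(methoxymethoxy)-4-methylbenzoyl]-4,6-bis(methoxymethoxy)-3-(3-methylbut-2-en-1-yl)benzaldehyde (pestalone E tetrakis(methoxymethyl) ether) | CC(C)=CCc1c(OCOC)cc(OCOC)c(C=O)c1C(=O)c1c(OCOC)cc(C)c(Cl)c1OCOC | intermediate
17 | pestalone E, 2-(3-chloro-2,6-dihydroxy-4-methylbenzoyl)-4,6-dihydroxy-3-(3-methylbut-2-en-1-yl)benzaldehyde | CC(C)=CCc1c(O)cc(O)c(C=O)c1C(=O)c1c(O)cc(C)c(Cl)c1O | target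

## Step count and risks

Total: 9 steps. Longest linear sequence: 7 steps (steps 1 to 5, 8 and 9, from 2,4,6-trihydroxybenzaldehyde); ring B joins after two steps (6 and 7).

**Step 8 (key step).** The most likely failure is slow transmetalation of the doubly ortho-substituted arylzinc onto the aroyl–palladium intermediate. That intermediate could then be diverted by insertion of the neighbouring prenyl alkene (cyclisation to an indanone) or by reduction with loss of the triflate. CO at pressure may also slow the oxidative addition.

The fallback keeps CO as the source of C7 but replaces the crowded transmetalation and reductive elimination by a polar addition. It sets out from 9 and rejoins the route at 17.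
- 9 is converted with trimethyl orthoformate and catalytic pyridinium p-toluenesulfonate in methanol into 2-(dimethoxymethyl)-3,5-bis(methoxymethoxy)-6-(3-methylbut-2-en-1-yl)phenyl trifluoromethanesulfonate F1.
- Palladium-catalysed reductive carbonylation (Pd(OAc)2, 1,3-bis(diphenylphosphino)propane, CO at 1 bar, Et3SiH, Et3N, DMF, 70 °C) should turn the triflate into the aldehyde 2-(dimethoxymethyl)-3,5-bis(methoxymethoxy)-6-(3-methylbut-2-en-1-yl)benzaldehyde F2.
- Aryllithium 14, made from 12 as in step 8, is added at −78 °C to give racemic [3-chloro-2,6-bis(methoxymethoxy)-4-methylphenyl][2-(dimethoxymethyl)-3,5-bis(methoxymethoxy)-6-(3-methylbut-2-en-1-yl)phenyl]methanol F3.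
- Oxidation with Dess–Martin periodinane gives [3-chloro-2,6-bis(methoxymethoxy)-4-methylphenyl][2-(dimethoxymethyl)-3,5-bis(methoxymethoxy)-6-(3-methylbut-2-en-1-yl)phenyl]methanone F4.
- The conditions of step 9 then cleave the four MOM ethers and the dimethyl acetal together to give 17.

**Step 9.** Acid-promoted addition of the C2 hydroxyl to the prenyl double bond (closure to a dimethylchroman) may compete with acetal cleavage, and the keto aldehyde may be held as a cyclic acetal in acidic methanol.

The fallback avoids protic acid. It sets out from 16 and rejoins at 17. Trimethylsilyl triflate with 2,2'-bipyridyl in CH2Cl2 at 0 °C should exchange the aromatic MOM ethers for silyl ethers, giving 2-[3-chloro-4-methyl-2,6-bis(trimethylsilyloxy)benzoyl]-3-(3-methylbut-2-en-1-yl)-4,6-bis(trimethylsilyloxy)benzaldehyde F5. Addition of water hydrolyses F5 to 17 under near-neutral conditions.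

**Step 3.** At 190 °C the allyl group may migrate through the formyl-bearing ortho carbon (onward shift to the para position or loss of the formyl group), and a MOM group may be lost thermally.

The fallback drops the Claisen and metathesis sequence. It sets out from 1 and rejoins at 8. The phenoxide of 1 is C-alkylated with prenyl bromide (DBU, THF, 0 °C to rt); because 1 is symmetric only one mono-C-prenyl product is possible, 2,4,6-trihydroxy-3-(3-methylbut-2-en-1-yl)benzaldehyde F6. Bis-protection with MOMCl and i-Pr2NEt should then leave free the hydroxyl that is both chelated and flanked by the prenyl group, giving 8. This is shorter, but O-alkylation and double alkylation are expected to cost material, which is why it is held in reserve.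

**Step 6.** Chlorination may go on to the dichloride or occur in part at the carbon between the two hydroxyls, because free orcinol is very reactive.

The fallback inverts the order. It sets out from 10 and rejoins at 12. Orcinol is first protected (MOMCl, i-Pr2NEt) as 1,3-bis(methoxymethoxy)-5-methylbenzene F7. The less activated bis-ether is then chlorinated with N-chlorosuccinimide in acetonitrile, where substitution para to one ether and next to the methyl group is the usual outcome for 3,5-dialkoxytoluenes, giving 12.

## Further compounds

F1 | step 8 | 2-(dimethoxymethyl)-3,5-bis(methoxymethoxy)-6-(3-methylbut-2-en-1-yl)phenyl trifluoromethanesulfonate | CC(C)=CCc1c(OCOC)cc(OCOC)c(C(OC)OC)c1OS(=O)(=O)C(F)(F)F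
F2 | step 8 | 2-(dimethoxymethyl)-3,5-bis(methoxymethoxy)-6-(3-methylbut-2-en-1-yl)benzaldehyde | CC(C)=CCc1c(OCOC)cc(OCOC)c(C(OC)OC)c1C=O
F3 | step 8 | [3-chloro-2,6-bis(methoxymethoxy)-4-methylphenyl][2-(dimethoxymethyl)-3,5-bis(methoxymethoxy)-6-(3-methylbut-2-en-1-yl)phenyl]methanol (racemic) | CC(C)=CCc1c(OCOC)cc(OCOC)c(C(OC)OC)c1C(O)c1c(OCOC)cc(C)c(Cl)c1OCOC
F4 | step 8 | [3-chloro-2,6-bis(methoxymethoxy)-4-methylphenyl][2-(dimethoxymethyl)-3,5-bis(methoxymethoxy)-6-(3-methylbut-2-en-1-yl)phenyl]methanone | CC(C)=CCc1c(OCOC)cc(OCOC)c(C(OC)OC)c1C(=O)c1c(OCOC)cc(C)c(Cl)c1OCOC
F5 | step 9 | 2-[3-chloro-4-methyl-2,6-bis(trimethylsilyloxy)benzoyl]-3-(3-methylbut-2-en-1-yl)-4,6-bis(trimethylsilyloxy)benzaldehyde | CC(C)=CCc1c(O[Si](C)(C)C)cc(O[Si](C)(C)C)c(C=O)c1C(=O)c1c(O[Si](C)(C)C)cc(C)c(Cl)c1O[Si](C)(C)C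
F6 | step 3 | 2,4,6-trihydroxy-3-(3-methylbut-2-en-1-yl)benzaldehyde | CC(C)=CCc1c(O)cc(O)c(C=O)c1O
F7 | step 6 | 1,3-bis(methoxymethoxy)-5-methylbenzene | Cc1cc(OCOC)cc(OCOC)c1
A1 | alternative 1 | 4-chloro-3-methylcyclobut-2-en-1-one | O=C1C=C(C)C1Cl
A2 | alternative 1 | ({3-[2-(dimethoxymethyl)-3,5-bis(methoxymethoxy)-6-(3-methylbut-2-en-1-yl)phenyl]prop-1-yn-1-yl}oxy)tri(propan-2-yl)silane | CC(C)=CCc1c(OCOC)cc(OCOC)c(C(OC)OC)c1CC#CO[Si](C(C)C)(C(C)C)C(C)C
A3 | alternative 1 | 6-chloro-2-{[2-(dimethoxymethyl)-3,5-bis(methoxymethoxy)-6-(3-methylbut-2-en-1-yl)phenyl]methyl}-5-methyl-3-[tri(propan-2-yl)silyloxy]phenol | Cc1cc(O[Si](C(C)C)(C(C)C)C(C)C)c(Cc2c(CC=C(C)C)c(OCOC)cc(OCOC)c2C(OC)OC)c(O)c1Cl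
A4 | alternative 2 | 1-methoxy-7-methyl-1,3-bis(trimethylsilyloxy)octa-1,3,6-triene | COC(O[Si](C)(C)C)=CC(O[Si](C)(C)C)=CCC=C(C)C
A5 | alternative 2 | 4-[3-chloro-2,6-bis(methoxymethoxy)-4-methylphenyl]-4-oxobut-2-ynal | O=CC#CC(=O)c1c(OCOC)cc(C)c(Cl)c1OCOC
A6 | alternative 2 | 2-[3-chloro-2,6-bis(methoxymethoxy)-4-methylbenzoyl]-4,6-dihydroxy-3-(3-methylbut-2-en-1-yl)benzaldehyde | CC(C)=CCc1c(O)cc(O)c(C=O)c1C(=O)c1c(OCOC)cc(C)c(Cl)c1OCOC
A7 | alternative 3 | 2-(dimethoxymethyl)-3,5-bis(methoxymethoxy)-6-(3-methylbut-2-en-1-yl)benzoic acid | CC(C)=CCc1c(OCOC)cc(OCOC)c(C(OC)OC)c1C(=O)O
A8 | alternative 3 | 4-chloro-3-(methoxymethoxy)-5-methyl-2-(trimethylsilyl)phenyl trifluoromethanesulfonate | C[Si](C)(C)c1c(OS(=O)(=O)C(F)(F)F)cc(C)c(Cl)c1OCOC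
A9 | alternative 3 | 4-chloro-3-(methoxymethoxy)-5-methyl-1,2-didehydrobenzene | COCOC1=C(Cl)C(C)=CC#C1
A10 | alternative 3 | [3-chloro-6-hydroxy-2-(methoxymethoxy)-4-methylphenyl][2-(dimethoxymethyl)-3,5-bis(methoxymethoxy)-6-(3-methylbut-2-en-1-yl)phenyl]methanone | CC(C)=CCc1c(OCOC)cc(OCOC)c(C(OC)OC)c1C(=O)c1c(O)cc(C)c(Cl)c1OCOC
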